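**Plan**
- Retrosynthesis: remove the two MOM ethers; cut C4–C3 of ring C (the α-ketol C4(=O)–C3H(OH), with C4 on ring A, is an acyloin retron) to give a dialdehyde; cut the two aryl–prenyl bonds (C6, C3′) to a dibromide plus prenylstannane; cut the O1–C2 ether bond to a salicylaldehyde phenol plus an α-bromo arylacetate.
- Forward: ring A and ring B pieces are joined by O-alkylation (O1–C2), both carbonyls are reduced to a diol, both prenyl groups are installed in one double Stille coupling, the diol is oxidised to the dialdehyde, and ring C is closed last, followed by MOM removal.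
- Enabling feature: C4 is an aryl aldehyde carbon on ring A (acyl-anion donor) and C3 an aliphatic formyl carbon (acceptor); the C2–H between ring B, O1 and that formyl group is acidic, so C2 racemises in the precursor.
- Stereochemistry: C3 (R) comes from the chiral triazolylidene catalyst and C2 (R) from dynamic kinetic resolution in the same ring closure, giving the trans-(2R,3R) ketol; no later step touches either centre.

Key step: step 8

Assumption: the sense of induction of the aminoindanol-derived triazolium salt on this new substrate class cannot be known in advance; both antipodes are commercial, and the one that furnishes (2R,3R)-14 in a pilot run on 13 is to be used.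

**Step 1**
Reactants: 1 5-bromo-2,4-dihydroxybenzaldehyde; 2 chloromethyl methyl ether (MOMCl)
Product: 3 5-bromo-2-hydroxy-4-(methoxymethoxy)benzaldehyde
Conditions: MOMCl (1.05 equiv), K2CO3, acetone, 0 °C to rt
Reagents that add atoms: chloromethyl methyl ether, COCCl
Why: Williamson-type MOM ether formation should be selective for O4, the more acidic and unhindered phenol, because the 2-OH is held in a hydrogen bond to the formyl group.

**Step 2**
Reactants: 4 methyl 2-(3-bromo-4-hydroxyphenyl)acetate; 2 chloromethyl methyl ether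
Product: 5 methyl 2-[3-bromo-4-(methoxymethoxy)phenyl]acetate
Conditions: MOMCl, K2CO3, acetone, 0 °C to rt
Reagents that add atoms: chloromethyl methyl ether, COCCl
Why: MOM ether formation at the only phenol under mild carbonate conditions that leave the methyl ester intact.

**Step 3**
Reactants: 5 methyl 2-[3-bromo-4-(methoxymethoxy)phenyl]acetate; 6 N-bromosuccinimide
Product: 8 methyl 2-bromo-2-[3-bromo-4-(methoxymethoxy)phenyl]acetate (racemic), via silyl ketene acetal 7 (not isolated)
Conditions: LiN(SiMe3)2, Me3SiCl, THF, −78 °C; then NBS, −78 to 0 °C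
Reagents that add atoms: N-bromosuccinimide, O=C1CCC(=O)N1Br
Why: Enolate silylation followed by electrophilic α-bromination of the ketene silyl acetal is an ionic alternative to radical benzylic bromination that should spare the MOM acetal and the ring; the new centre is racemic, as intended.

**Step 4**
Reactants: 3 5-bromo-2-hydroxy-4-(methoxymethoxy)benzaldehyde; 8 methyl 2-bromo-2-[3-bromo-4-(methoxymethoxy)phenyl]acetate
Product: 9 methyl 2-[4-bromo-2-formyl-5-(methoxymethoxy)phenoxy]-2-[3-bromo-4-(methoxymethoxy)phenyl]acetate (racemic)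
Conditions: K2CO3, DMF, 0 °C to rt
Reagents that add atoms: none
Why: Williamson ether synthesis (SN2 of the phenoxide on the activated secondary benzylic α-bromo ester) forms the O1–C2 bond, and at or below room temperature the reversible aldol of the product onto its own formyl group should not compete.

**Step 5**
Reactants: 9 methyl 2-[4-bromo-2-formyl-5-(methoxymethoxy)phenoxy]-2-[3-bromo-4-(methoxymethoxy)phenyl]acetate
Product: 10 2-[4-bromo-2-(hydroxymethyl)-5-(methoxymethoxy)phenoxy]-2-[3-bromo-4-(methoxymethoxy)phenyl]ethan-1-ol (racemic)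
Conditions: LiAlH4, THF, 0 °C
Reagents that add atoms: none
Why: Hydride reduction of ester and aldehyde to the diol removes every enolisable and electrophilic carbonyl before the hot, basic coupling step, while aryl bromides and MOM ethers are inert to LiAlH4 at 0 °C.

**Step 6**
Reactants: 10 2-[4-bromo-2-(hydroxymethyl)-5-(methoxymethoxy)phenoxy]-2-[3-bromo-4-(methoxymethoxy)phenyl]ethan-1-ol; 11 tributyl(3-methylbut-2-en-1-yl)stannane (2.6 equiv)
Product: 12 2-[2-(hydroxymethyl)-5-(methoxymethoxy)-4-(3-methylbut-2-en-1-yl)phenoxy]-2-[4-(methoxymethoxy)-3-(3-methylbut-2-en-1-yl)phenyl]ethan-1-ol (racemic)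
Conditions: Pd(PPh3)4 (10 mol %), CsF, DMF, 90 °C
Reagents that add atoms: tributyl(3-methylbut-2-en-1-yl)stannane, CC(C)=CC[Sn](CCCC)(CCCC)CCCC
Why: Double Stille coupling, in which zerovalent palladium inserts into each aryl bromide, fluoride assists prenyl transfer from tin, and reductive elimination at the less hindered primary terminus of the allyl ligand should give the linear prenyl arenes; free alcohols are tolerated.

**Step 7**
Reactants: 12 2-[2-(hydroxymethyl)-5-(methoxymethoxy)-4-(3-methylbut-2-en-1-yl)phenoxy]-2-[4-(methoxymethoxy)-3-(3-methylbut-2-en-1-yl)phenyl]ethan-1-ol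
Product: 13 2-[2-formyl-5-(methoxymethoxy)-4-(3-methylbut-2-en-1-yl)phenoxy]-2-[4-(methoxymethoxy)-3-(3-methylbut-2-en-1-yl)phenyl]acetaldehyde (racemic, configurationally labile; passed through a short silica plug and used at once)
Conditions: Dess–Martin periodinane (3 equiv), CH2Cl2, 0 °C to rt
Reagents that add atoms: none
Why: Dess–Martin oxidation should convert the benzylic and the primary alcohol into aldehydes under near-neutral, base-free conditions that spare the prenyl alkenes and MOM ethers; the C2 configuration is irrelevant here because it is set in step 8.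

**Step 8**
Reactants: 13 2-[2-formyl-5-(methoxymethoxy)-4-(3-methylbut-2-en-1-yl)phenoxy]-2-[4-(methoxymethoxy)-3-(3-methylbut-2-en-1-yl)phenyl]acetaldehyde
Product: 14 (2R,3R)-3-hydroxy-7-(methoxymethoxy)-2-[4-(methoxymethoxy)-3-(3-methylbut-2-en-1-yl)phenyl]-6-(3-methylbut-2-en-1-yl)-2,3-dihydro-4H-chromen-4-one
Conditions: cis-2-(pentafluorophenyl)-5a,10b-dihydro-4H,6H-indeno[2,1-b][1,2,4]triazolo[4,3-d][1,4]oxazinium tetrafluoroborate (15 mol %, enantiomer giving 2R,3R), i-Pr2NEt (30 mol %), toluene, argon, 0 °C to rt
Reagents that add atoms: none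
Why: Proposed new method: the triazolylidene adds to the aryl aldehyde carbon (the future C4) of 13, proton transfer gives the enaminol acyl-anion equivalent, and this adds to the aliphatic formyl carbon (the future C3) before the carbene is expelled, so that ketone, carbinol and ring C arise in one redox-neutral event. The closest known reaction type is the enantioselective NHC-catalysed intramolecular crossed benzoin of salicylaldehyde-tethered ketones to 3-hydroxychroman-4-ones, together with dynamic kinetic resolution in NHC benzoin additions to α-keto esters that carry a labile β-stereocentre; an aldehyde acceptor with a racemising α-centre in this ring closure is the new element. Ring C closes in the 6-exo-trig mode, the nucleophilic C4 attacking the C3 carbonyl whose oxygen stays outside the ring. C3 is controlled by the catalyst, whose indane wall shields one face of the enaminol while the enol O–H hydrogen-bonds the incoming aldehyde; C2 is controlled by dynamic kinetic resolution, because the C2–H between ring B, O1 and the formyl group enolises fast with i-Pr2NEt and only the enantiomer that can place ring B pseudo-equatorial and trans to the forming alkoxide in the half-chair transition state closes quickly. The step needs the aryl aldehyde and not the aliphatic one to become the donor, which should follow from the α,α-disubstitution of the aliphatic aldehyde (slow carbene addition) and from the reversibility of the benzoin, the ketone conjugated to the 2,4-dioxygenated ring A being the thermodynamic sink over the 4-hydroxychroman-3-one. It also needs the 5-exo aldol of the C2 enol onto the aryl aldehyde and the loss of aryloxide from a carbene adduct at C3 to remain slow or reversible, for which the weak amine base, the low temperature and the same steric shielding of C3 are relied on.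

**Step 9**
Reactants: 14 (2R,3R)-3-hydroxy-7-(methoxymethoxy)-2-[4-(methoxymethoxy)-3-(3-methylbut-2-en-1-yl)phenyl]-6-(3-methylbut-2-en-1-yl)-2,3-dihydro-4H-chromen-4-one
Product: 15 lespeflorin B1, (2R,3R)-3,7-dihydroxy-2-[4-hydroxy-3-(3-methylbut-2-en-1-yl)phenyl]-6-(3-methylbut-2-en-1-yl)-2,3-dihydro-4H-chromen-4-one
Conditions: 3 M aq. HCl, MeOH, 40 °C, short reaction time
Reagents that add atoms: none
Why: Acid-catalysed acetal exchange of the two aryl MOM ethers with methanol should free both phenols under conditions mild enough to leave the trans-ketol and the prenyl groups untouched; no stereocentre is involved.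

**Compound list**
1 | 5-bromo-2,4-dihydroxybenzaldehyde | O=Cc1cc(Br)c(O)cc1O | starting material
2 | chloromethyl methyl ether | COCCl | starting material
3 | 5-bromo-2-hydroxy-4-(methoxymethoxy)benzaldehyde | O=Cc1cc(Br)c(OCOC)cc1O | intermediate
4 | methyl 2-(3-bromo-4-hydroxyphenyl)acetate | COC(=O)Cc1ccc(O)c(Br)c1 | starting material
5 | methyl 2-[3-bromo-4-(methoxymethoxy)phenyl]acetate | COC(=O)Cc1ccc(OCOC)c(Br)c1 | intermediate
6 | N-bromosuccinimide | O=C1CCC(=O)N1Br | starting material
7 | ({2-[3-bromo-4-(methoxymethoxy)phenyl]-1-methoxyethenyl}oxy)trimethylsilane (silyl ketene acetal, not isolated) | COC(O[Si](C)(C)C)=Cc1ccc(OCOC)c(Br)c1 | intermediate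
8 | methyl 2-bromo-2-[3-bromo-4-(methoxymethoxy)phenyl]acetate (racemic) | COC(=O)C(Br)c1ccc(OCOC)c(Br)c1 | intermediate
9 | methyl 2-[4-bromo-2-formyl-5-(methoxymethoxy)phenoxy]-2-[3-bromo-4-(methoxymethoxy)phenyl]acetate (racemic) | COC(=O)C(Oc1cc(OCOC)c(Br)cc1C=O)c1ccc(OCOC)c(Br)c1 | intermediate
10 | 2-[4-bromo-2-(hydroxymethyl)-5-(methoxymethoxy)phenoxy]-2-[3-bromo-4-(methoxymethoxy)phenyl]ethan-1-ol (racemic) | OCC(Oc1cc(OCOC)c(Br)cc1CO)c1ccc(OCOC)c(Br)c1 | intermediate
11 | tributyl(3-methylbut-2-en-1-yl)stannane | CC(C)=CC[Sn](CCCC)(CCCC)CCCC | starting material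
12 | 2-[2-(hydroxymethyl)-5-(methoxymethoxy)-4-(3-methylbut-2-en-1-yl)phenoxy]-2-[4-(methoxymethoxy)-3-(3-methylbut-2-en-1-yl)phenyl]ethan-1-ol (racemic) | OCC(Oc1cc(OCOC)c(CC=C(C)C)cc1CO)c1ccc(OCOC)c(CC=C(C)C)c1 | intermediate
13 | 2-[2-formyl-5-(methoxymethoxy)-4-(3-methylbut-2-en-1-yl)phenoxy]-2-[4-(methoxymethoxy)-3-(3-methylbut-2-en-1-yl)phenyl]acetaldehyde (racemic) | O=CC(Oc1cc(OCOC)c(CC=C(C)C)cc1C=O)c1ccc(OCOC)c(CC=C(C)C)c1 | intermediate
14 | (2R,3R)-3-hydroxy-7-(methoxymethoxy)-2-[4-(methoxymethoxy)-3-(3-methylbut-2-en-1-yl)phenyl]-6-(3-methylbut-2-en-1-yl)-2,3-dihydro-4H-chromen-4-one | CC(C)=CCc1cc([C@H]2Oc3cc(OCOC)c(CC=C(C)C)cc3C(=O)[C@@H]2O)ccc1OCOC | intermediate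
15 | lespeflorin B1, (2R,3R)-3,7-dihydroxy-2-[4-hydroxy-3-(3-methylbut-2-en-1-yl)phenyl]-6-(3-methylbut-2-en-1-yl)-2,3-dihydro-4H-chromen-4-one | CC(C)=CCc1cc([C@H]2Oc3cc(O)c(CC=C(C)C)cc3C(=O)[C@@H]2O)ccc1O | target

**Step count:** 9 steps in total. Longest linear sequence: 8 steps (from 4 through steps 2 to 9).

**Steps most likely to fail**

Step 8. The wrong aldehyde may become the donor (leading to the 4-hydroxychroman-3-one). A carbene adduct at C3 may expel the aryloxide. The C2 enol may undergo aldol addition to the aryl aldehyde. Racemisation at C2 may be slow relative to ring closure, so that diastereo- and enantiocontrol are lost. Fallback with known chemistry, setting out from 13: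
- Reductive pinacol cyclisation with SmI2 (THF, t-BuOH, −78 °C) forms the same C3–C4 bond and should give the racemic 2,3-trans-3,4-cis-7-(methoxymethoxy)-2-[4-(methoxymethoxy)-3-(3-methylbut-2-en-1-yl)phenyl]-6-(3-methylbut-2-en-1-yl)chromane-3,4-diol F1.
- Selective oxidation of the benzylic C4 alcohol with MnO2 (CH2Cl2, rt) should then give racemic trans-3-hydroxy-7-(methoxymethoxy)-2-[4-(methoxymethoxy)-3-(3-methylbut-2-en-1-yl)phenyl]-6-(3-methylbut-2-en-1-yl)chroman-4-one F2. Any 2,3-cis material is equilibrated at C3 with Et3N.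
- Preparative chromatography on a chiral stationary phase separates the enantiomers, and the route is rejoined at 14.

Step 6. The prenylpalladium intermediate may lose regiocontrol (coupling at the tertiary terminus gives 1,1-dimethylallyl arenes), and the second coupling at the electron-rich bromide may stall. Fallback, setting out from 10: Stille coupling with allyltributylstannane (Pd(PPh3)4, CsF, DMF, 90 °C), where the transferred group has equivalent termini, should give 2-[2-(hydroxymethyl)-5-(methoxymethoxy)-4-(prop-2-en-1-yl)phenoxy]-2-[4-(methoxymethoxy)-3-(prop-2-en-1-yl)phenyl]ethan-1-ol F3. Cross-metathesis with excess 2-methyl-2-butene (second-generation Grubbs catalyst, CH2Cl2, 40 °C) then converts both allyl groups into prenyl groups, and the route is rejoined at 12.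

Step 9. The freed phenols may add under acid catalysis to the neighbouring prenyl double bonds (dimethylchroman formation), and C2 may epimerise through acid-promoted reversible opening of ring C. Fallback, setting out from 14: Me3SiOTf with 2,2′-bipyridyl (CH3CN, 0 °C) transfers silyl groups to the aryl oxygens (and the 3-OH) without free Brønsted acid. This should give (2R,3R)-3,7-bis(trimethylsilyloxy)-2-[4-(trimethylsilyloxy)-3-(3-methylbut-2-en-1-yl)phenyl]-6-(3-methylbut-2-en-1-yl)-2,3-dihydro-4H-chromen-4-one F4. Hydrolysis with water at rt near neutral pH then gives 15.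

**Further compounds**
F1 | step 8 | rac-(2R,3S,4S)-7-(methoxymethoxy)-2-[4-(methoxymethoxy)-3-(3-methylbut-2-en-1-yl)phenyl]-6-(3-methylbut-2-en-1-yl)-3,4-dihydro-2H-chromene-3,4-diol (racemate, both enantiomers written) | CC(C)=CCc1cc([C@H]2Oc3cc(OCOC)c(CC=C(C)C)cc3[C@H](O)[C@@H]2O)ccc1OCOC.CC(C)=CCc1cc([C@@H]2Oc3cc(OCOC)c(CC=C(C)C)cc3[C@@H](O)[C@H]2O)ccc1OCOC
F2 | step 8 | rac-(2R,3R)-3-hydroxy-7-(methoxymethoxy)-2-[4-(methoxymethoxy)-3-(3-methylbut-2-en-1-yl)phenyl]-6-(3-methylbut-2-en-1-yl)-2,3-dihydro-4H-chromen-4-one (racemate, both enantiomers written) | CC(C)=CCc1cc([C@H]2Oc3cc(OCOC)c(CC=C(C)C)cc3C(=O)[C@@H]2O)ccc1OCOC.CC(C)=CCc1cc([C@@H]2Oc3cc(OCOC)c(CC=C(C)C)cc3C(=O)[C@H]2O)ccc1OCOC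
F3 | step 6 | 2-[2-(hydroxymethyl)-5-(methoxymethoxy)-4-(prop-2-en-1-yl)phenoxy]-2-[4-(methoxymethoxy)-3-(prop-2-en-1-yl)phenyl]ethan-1-ol (racemic) | OCC(Oc1cc(OCOC)c(CC=C)cc1CO)c1ccc(OCOC)c(CC=C)c1
F4 | step 9 | (2R,3R)-3,7-bis(trimethylsilyloxy)-2-[4-(trimethylsilyloxy)-3-(3-methylbut-2-en-1-yl)phenyl]-6-(3-methylbut-2-en-1-yl)-2,3-dihydro-4H-chromen-4-one | CC(C)=CCc1cc([C@H]2Oc3cc(O[Si](C)(C)C)c(CC=C(C)C)cc3C(=O)[C@@H]2O[Si](C)(C)C)ccc1O[Si](C)(C)C
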